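The chroman is disconnected at O1–C2. C2 is a tertiary ether carbon flanked by the E C1′=C2′ alkene of the side chain, which is the pattern left when a phenol oxygen adds to the methyl-substituted end of a C2=C1′=C2′ allene and the central carbon takes up a proton. One enantioselective gold(I)-catalysed hydroalkoxylation of a racemic vinylallene should therefore close the pyran ring, set C2 (R) and fix the 1′E geometry, while the 3′Z alkene is brought in from a (Z)-enal. The precursor is a 2-alkylhydroquinone whose chain holds a 3,4-allene and a 6Z alkene; it is assembled from an arylbutyne, the enal and a methylcuprate and desilylated just before ring closure.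

Key step: step 14

Assumption: the sense of induction of the bisphosphine–digold catalyst on this substrate type cannot be predicted with confidence, so the (S)-ligand is written and its antipode is used if a first analytical run shows the (S)-chroman.

Remark (structure check): the target is (2R,1′E,3′Z) and the precursor carries the 6Z alkene that becomes 3′Z. The spectator hydroxyl of the precursor is para to the reacting hydroxyl and meta to the side chain. Neither skeleton needs correction.

Remark (precursor design): the hydroquinone is set free from its bis-silyl ether only in the step before ring closure. The gold catalyst is freed of silver before use, because Ag(I) oxidises hydroquinones. Compounds 19 and 20 are kept at or below 0 °C, because a (Z)-vinylallene with a cis allylic CH2 is prone to a thermal [1,5]-hydrogen shift.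

Step 1
Reactants: 1 β-cyclocitral
Product: 2 β-cyclogeraniol [(2,6,6-trimethylcyclohex-1-en-1-yl)methanol]
Conditions: NaBH4, MeOH, 0 °C
Reagents that add atoms: none
Why: Borohydride 1,2-reduction of the hindered conjugated aldehyde gives the primary allylic alcohol and leaves the tetrasubstituted alkene untouched.

Step 2
Reactants: 2 β-cyclogeraniol
Product: 3 β-cyclogeranyl bromide [2-(bromomethyl)-1,3,3-trimethylcyclohex-1-ene]
Conditions: PBr3, pyridine (cat.), Et2O, −10 → 0 °C; used crude
Reagents that add atoms: phosphorus tribromide, BrP(Br)Br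
Why: Conversion of a primary allylic alcohol into its bromide with PBr3 (SN2 on the phosphite ester) should proceed without allylic shift, because the tetrasubstituted ring alkene is the favoured isomer.

Step 3
Reactants: 4 propyne; 3 β-cyclogeranyl bromide
Product: 7 methyl 5-(2,6,6-trimethylcyclohex-1-en-1-yl)pent-2-ynoate, via 1,3-dilithiopropyne 5 (not isolated), via lithium acetylide 6 (not isolated)
Conditions: 4, n-BuLi (2 equiv), TMEDA, Et2O–hexane, −78 → 0 °C; then 3, −78 → 0 °C; then ClCO2Me, −78 °C
Reagents that add atoms: methyl chloroformate, COC(=O)Cl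
Why: Propargylation of an allylic bromide with 1,3-dilithiopropyne takes place at the sp3 carbanion and leaves the lithium acetylide, which is C-acylated by the chloroformate in the same flask (acetylide alkoxycarbonylation).

Step 4
Reactants: 7 methyl 5-(2,6,6-trimethylcyclohex-1-en-1-yl)pent-2-ynoate
Product: 8 methyl (2Z)-3-methyl-5-(2,6,6-trimethylcyclohex-1-en-1-yl)pent-2-enoate
Conditions: Me2CuLi (CuI, 2 MeLi), THF, −78 °C; MeOH then aq NH4Cl at −78 °C
Reagents that add atoms: lithium dimethylcuprate, [Li+].C[Cu-]C (prepared from methyllithium, [Li]C, and CuI)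
Why: Organocuprate conjugate addition to an ynoate is a syn carbocupration at −78 °C, so after cold protonation with retention the chain and the ester are cis, which is the 2Z geometry.

Step 5
Reactants: 8 methyl (2Z)-3-methyl-5-(2,6,6-trimethylcyclohex-1-en-1-yl)pent-2-enoate
Product: 9 (2Z)-3-methyl-5-(2,6,6-trimethylcyclohex-1-en-1-yl)pent-2-en-1-ol
Conditions: DIBAL-H (2.2 equiv), CH2Cl2, −78 → 0 °C; Rochelle salt
Reagents that add atoms: none
Why: DIBAL-H 1,2-reduction of the enoate should give the allylic alcohol with the Z alkene unchanged.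

Step 6
Reactants: 9 (2Z)-3-methyl-5-(2,6,6-trimethylcyclohex-1-en-1-yl)pent-2-en-1-ol
Product: 10 (2Z)-3-methyl-5-(2,6,6-trimethylcyclohex-1-en-1-yl)pent-2-enal
Conditions: activated MnO2 (excess), CH2Cl2, 0 °C → rt, dark; used promptly
Reagents that add atoms: none
Why: Allylic oxidation with activated MnO2 is selective for allylic alcohols and neutral, so the Z-enal should form without isomerisation to the E isomer.

Step 7
Reactants: 11 6-hydroxycoumarin
Product: 12 6-hydroxychroman-2-one (6-hydroxy-3,4-dihydrocoumarin)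
Conditions: H2 (1–3 atm), 10% Pd/C, AcOH, rt
Reagents that add atoms: none
Why: Heterogeneous catalytic hydrogenation saturates the conjugated C3=C4 bond of the coumarin and leaves the lactone and the arene intact.

Step 8
Reactants: 12 6-hydroxychroman-2-one
Product: 13 chromane-2,6-diol (lactol)
Conditions: DIBAL-H (2.3 equiv), CH2Cl2–THF, −78 °C; Rochelle salt; used crude
Reagents that add atoms: none
Why: DIBAL-H partial reduction of a lactone stops at the tetrahedral aluminate at −78 °C and gives the lactol on work-up, one extra equivalent of hydride being consumed by the phenol.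

Step 9
Reactants: 13 chromane-2,6-diol
Product: 14 2-(but-3-yn-1-yl)benzene-1,4-diol
Conditions: dimethyl (1-diazo-2-oxopropyl)phosphonate, K2CO3, degassed MeOH, 0 °C → rt, Ar
Reagents that add atoms: dimethyl (1-diazo-2-oxopropyl)phosphonate, COP(=O)(OC)C(=[N+]=[N-])C(C)=O
Why: Ohira–Bestmann homologation (Seyferth–Gilbert type) acts on the hydroxy aldehyde tautomer of the lactol and turns the formyl carbon into the terminal alkyne, air being excluded because of the hydroquinone.

Step 10
Reactants: 14 2-(but-3-yn-1-yl)benzene-1,4-diol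
Product: 15 2-(but-3-yn-1-yl)-1,4-bis[(tert-butyldimethylsilyl)oxy]benzene
Conditions: TBSCl, imidazole, DMF, rt
Reagents that add atoms: tert-butyldimethylsilyl chloride, CC(C)(C)[Si](C)(C)Cl
Why: Silylation of both phenols with TBSCl and imidazole masks the acidic OH groups for the organolithium and cuprate steps and is removable by fluoride.

Step 11
Reactants: 15 2-(but-3-yn-1-yl)-1,4-bis[(tert-butyldimethylsilyl)oxy]benzene; 10 (2Z)-3-methyl-5-(2,6,6-trimethylcyclohex-1-en-1-yl)pent-2-enal
Product: 18 rac-(6Z)-1-{2,5-bis[(tert-butyldimethylsilyl)oxy]phenyl}-7-methyl-9-(2,6,6-trimethylcyclohex-1-en-1-yl)non-6-en-3-yn-5-yl acetate, via lithium acetylide 16 (not isolated), via lithium alkoxide 17 (not isolated)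
Conditions: n-BuLi, THF, −78 °C; then 10, −78 °C; then Ac2O, −78 → 0 °C
Reagents that add atoms: acetic anhydride, CC(=O)OC(C)=O
Why: Lithium acetylide 1,2-addition to the enal followed by in situ O-acetylation should give the propargylic acetate, and the carbinol centre is left racemic on purpose because it is erased when the allene is formed.

Step 12
Reactants: 18 rac-(6Z)-1-{2,5-bis[(tert-butyldimethylsilyl)oxy]phenyl}-7-methyl-9-(2,6,6-trimethylcyclohex-1-en-1-yl)non-6-en-3-yn-5-yl acetate
Product: 19 rac-2-[(6Z)-3,7-dimethyl-9-(2,6,6-trimethylcyclohex-1-en-1-yl)nona-3,4,6-trien-1-yl]-1,4-bis[(tert-butyldimethylsilyl)oxy]benzene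
Conditions: Me2CuLi (CuI, 2 MeLi), Et2O, −78 → −30 °C; aq NH4Cl/NH3; isolated and stored cold
Reagents that add atoms: lithium dimethylcuprate, [Li+].C[Cu-]C (prepared from methyllithium, [Li]C, and CuI)
Why: Anti-SN2′ displacement of a propargylic acetate by a dimethylcuprate (organocopper allene synthesis) delivers methyl to the alkyne carbon remote from the leaving group, while attack through the alkene would have to create a quaternary carbon and is disfavoured.

Step 13
Reactants: 19 rac-2-[(6Z)-3,7-dimethyl-9-(2,6,6-trimethylcyclohex-1-en-1-yl)nona-3,4,6-trien-1-yl]-1,4-bis[(tert-butyldimethylsilyl)oxy]benzene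
Product: 20 rac-2-[(6Z)-3,7-dimethyl-9-(2,6,6-trimethylcyclohex-1-en-1-yl)nona-3,4,6-trien-1-yl]benzene-1,4-diol
Conditions: TBAF, AcOH (1:1), THF, 0 °C, Ar; used at once
Reagents that add atoms: none
Why: Fluoride-mediated desilylation of the two aryl silyl ethers is fast at 0 °C, and the acetic acid buffer prevents phenoxide formation, which would invite oxidation of the hydroquinone or base-induced isomerisation of the vinylallene.

Step 14
Reactants: 20 rac-2-[(6Z)-3,7-dimethyl-9-(2,6,6-trimethylcyclohex-1-en-1-yl)nona-3,4,6-trien-1-yl]benzene-1,4-diol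
Product: 21 (2R)-2-methyl-2-[(1E,3Z)-4-methyl-6-(2,6,6-trimethylcyclohex-1-en-1-yl)hexa-1,3-dien-1-yl]-3,4-dihydro-2H-chromen-6-ol (CNP0275099.1)
Conditions: [(S)-DTBM-MeO-BIPHEP](AuCl)2 (2.5 mol%), AgOTs (5 mol%; premixed, AgCl filtered off), toluene, −20 °C, Ar, dark
Reagents that add atoms: none
Why: Proposed new method: the cationic gold(I) centre binds the C2=C1′ bond of the allene, the ortho hydroxyl attacks C2 from the face opposite to gold (outer-sphere anti oxyauration) and the vinylgold at C1′ is protonated with retention, so the O1–C2 bond and the 1′E alkene arise in one catalytic cycle. The closest known reaction type is the gold(I)-catalysed enantioselective exo-hydroalkoxylation of hydroxy allenes together with the dynamic kinetic hydroamination of racemic trisubstituted allenes; a phenol adding to a vinylallene has no precedent. The pyran ring is closed in a 6-exo-trig mode at the allene terminus C2, the C2=C1′ bond staying outside the ring. C2 is set by the chiral bisphosphine–digold pocket, which selects one face of C2 for O-attack, and gold should reversibly open the allene to a planar, pentadienyl-cation-like η1 complex, so that both enantiomers of 20 interconvert and drain through the faster diastereomeric pathway. Selectivity rests on the substrate: only the hydroxyl ortho to the chain can reach C2 through a six-membered transition state, the E geometry follows from the transition state that keeps the new quaternary C2 away from C3′ (A1,3 strain), and 4π carbocyclisation is disfavoured because both termini C2 and C4′ are fully substituted. The low temperature is meant to hold back the thermal [1,5]-hydrogen shift of the (Z)-vinylallene and to leave the 3′Z alkene untouched.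

Compound list
1 | β-cyclocitral (2,6,6-trimethylcyclohex-1-ene-1-carbaldehyde) | CC1=C(C=O)C(C)(C)CCC1 | starting material
2 | β-cyclogeraniol [(2,6,6-trimethylcyclohex-1-en-1-yl)methanol] | CC1=C(CO)C(C)(C)CCC1 | intermediate
3 | β-cyclogeranyl bromide [2-(bromomethyl)-1,3,3-trimethylcyclohex-1-ene] | CC1=C(CBr)C(C)(C)CCC1 | intermediate
4 | propyne | CC#C | starting material
5 | 1,3-dilithiopropyne (not isolated) | [Li]CC#C[Li] | intermediate
6 | lithium 4-(2,6,6-trimethylcyclohex-1-en-1-yl)but-1-yn-1-ide (not isolated) | [Li]C#CCCC1=C(C)CCCC1(C)C | intermediate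
7 | methyl 5-(2,6,6-trimethylcyclohex-1-en-1-yl)pent-2-ynoate | COC(=O)C#CCCC1=C(C)CCCC1(C)C | intermediate
8 | methyl (2Z)-3-methyl-5-(2,6,6-trimethylcyclohex-1-en-1-yl)pent-2-enoate | COC(=O)/C=C(C)\CCC1=C(C)CCCC1(C)C | intermediate
9 | (2Z)-3-methyl-5-(2,6,6-trimethylcyclohex-1-en-1-yl)pent-2-en-1-ol | OC/C=C(C)\CCC1=C(C)CCCC1(C)C | intermediate
10 | (2Z)-3-methyl-5-(2,6,6-trimethylcyclohex-1-en-1-yl)pent-2-enal | O=C/C=C(C)\CCC1=C(C)CCCC1(C)C | intermediate
11 | 6-hydroxycoumarin | O=C1C=Cc2cc(O)ccc2O1 | starting material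
12 | 6-hydroxychroman-2-one | O=C1CCc2cc(O)ccc2O1 | intermediate
13 | chromane-2,6-diol (racemic lactol) | OC1CCc2cc(O)ccc2O1 | intermediate
14 | 2-(but-3-yn-1-yl)benzene-1,4-diol | C#CCCc1cc(O)ccc1O | intermediate
15 | 2-(but-3-yn-1-yl)-1,4-bis[(tert-butyldimethylsilyl)oxy]benzene | C#CCCc1cc(O[Si](C)(C)C(C)(C)C)ccc1O[Si](C)(C)C(C)(C)C | intermediate
16 | lithium acetylide of 15 (not isolated) | [Li]C#CCCc1cc(O[Si](C)(C)C(C)(C)C)ccc1O[Si](C)(C)C(C)(C)C | intermediate
17 | lithium rac-(6Z)-1-{2,5-bis[(tert-butyldimethylsilyl)oxy]phenyl}-7-methyl-9-(2,6,6-trimethylcyclohex-1-en-1-yl)non-6-en-3-yn-5-olate (not isolated) | [Li]OC(C#CCCc1cc(O[Si](C)(C)C(C)(C)C)ccc1O[Si](C)(C)C(C)(C)C)/C=C(C)\CCC1=C(C)CCCC1(C)C | intermediate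
18 | rac-(6Z)-1-{2,5-bis[(tert-butyldimethylsilyl)oxy]phenyl}-7-methyl-9-(2,6,6-trimethylcyclohex-1-en-1-yl)non-6-en-3-yn-5-yl acetate | CC(=O)OC(C#CCCc1cc(O[Si](C)(C)C(C)(C)C)ccc1O[Si](C)(C)C(C)(C)C)/C=C(C)\CCC1=C(C)CCCC1(C)C | intermediate
19 | rac-2-[(6Z)-3,7-dimethyl-9-(2,6,6-trimethylcyclohex-1-en-1-yl)nona-3,4,6-trien-1-yl]-1,4-bis[(tert-butyldimethylsilyl)oxy]benzene | CC(CCc1cc(O[Si](C)(C)C(C)(C)C)ccc1O[Si](C)(C)C(C)(C)C)=C=C/C=C(C)\CCC1=C(C)CCCC1(C)C | intermediate
20 | rac-2-[(6Z)-3,7-dimethyl-9-(2,6,6-trimethylcyclohex-1-en-1-yl)nona-3,4,6-trien-1-yl]benzene-1,4-diol | Oc1ccc(O)cc1CCC(C)=C=C/C=C(C)\CCC1=C(C)CCCC1(C)C | intermediate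
21 | (2R)-2-methyl-2-[(1E,3Z)-4-methyl-6-(2,6,6-trimethylcyclohex-1-en-1-yl)hexa-1,3-dien-1-yl]-3,4-dihydro-2H-chromen-6-ol | CC1=C(CC/C(C)=C\C=C\[C@@]2(C)CCc3cc(O)ccc3O2)C(C)(C)CCC1 | target

Total step count: 14 steps.
Longest linear sequence: 10 steps (steps 1–6, then 11–14); the aryl branch (steps 7–10) joins at step 11.

Steps most likely to fail

1. Step 14 (Proposed new method). The catalyst may discriminate the two faces of C2 poorly for a phenol nucleophile. Allene racemisation may be slower than ring closure, which would show up as the 1′Z isomer or as eroded enantiopurity. The delocalised gold-bound cation may also scramble the 3′Z alkene or enter 4π carbocyclisation. The fallback uses known chemistry, sets out from alkyne 15 and alcohol 9, and returns at target 21: the stereocentre is made by palladium-catalysed asymmetric allylic etherification and the diene by olefination. Zirconium-catalysed carboalumination of 15 (Me3Al, cat. Cp2ZrCl2; ate complex with n-BuLi; paraformaldehyde) should give (2E)-5-{2,5-bis[(tert-butyldimethylsilyl)oxy]phenyl}-3-methylpent-2-en-1-ol F1. ClCO2Me and pyridine should give its methyl carbonate F2, and buffered TBAF the free hydroquinone (2E)-5-(2,5-dihydroxyphenyl)-3-methylpent-2-en-1-yl methyl carbonate F3. Pd2(dba)3·CHCl3 with a Trost bisphosphine ligand and AcOH in CH2Cl2 should close the ring by attack of the ortho phenol on the π-allyl complex, giving (2R)-2-ethenyl-2-methyl-3,4-dihydro-2H-chromen-6-ol F4, with the ligand antipode chosen for R. Silylation should give the silyl ether (2R)-6-[(tert-butyldimethylsilyl)oxy]-2-ethenyl-2-methylchromane F5. Lemieux–Johnson cleavage (cat. OsO4, NaIO4, 2,6-lutidine) should then give the non-epimerisable aldehyde (2R)-6-[(tert-butyldimethylsilyl)oxy]-2-methylchromane-2-carbaldehyde F6. In parallel, 9 is converted with CBr4 and PPh3 into (2Z)-1-bromo-3-methyl-5-(2,6,6-trimethylcyclohex-1-en-1-yl)pent-2-ene F7, and a Michaelis–Becker reaction with sodium diethyl phosphite should give diethyl [(2Z)-3-methyl-5-(2,6,6-trimethylcyclohex-1-en-1-yl)pent-2-en-1-yl]phosphonate F8. Horner–Wadsworth–Emmons reaction of lithiated F8 with F6 at −78 °C should form the 1′E alkene of the silyl ether of the target F9, and TBAF should release 21.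

2. Step 12. The acetate is both allylic and propargylic, so regiocontrol between SN2′ at the alkyne, SN2′ at the alkene and direct substitution may be lost. The acetate may ionise, and the (Z)-vinylallene may undergo a [1,5]-hydrogen shift during isolation. The fallback sets out from enal 10 and lactone 12 and returns at allene 19: the methyl group is placed first and hydride is delivered in the SN2′ step, on a leaving group that is propargylic only. Dibromo-olefination of 10 (CBr4, PPh3, Zn; first stage of the Corey–Fuchs reaction) should give (3Z)-1,1-dibromo-4-methyl-6-(2,6,6-trimethylcyclohex-1-en-1-yl)hexa-1,3-diene F10. Lactone 12 with MeLi (2.2 equiv, −78 °C) should give 2-methylchromane-2,6-diol F11, the cyclic hemiketal of the hydroxy ketone. F11 is silylated in its open form (TBSCl, imidazole) to 4-{2,5-bis[(tert-butyldimethylsilyl)oxy]phenyl}butan-2-one F12. F10 is treated with n-BuLi (2 equiv), F12 is added and the mixture is quenched with ClCO2Me. This should give in one flask the tertiary carbonate rac-(6Z)-1-{2,5-bis[(tert-butyldimethylsilyl)oxy]phenyl}-3,7-dimethyl-9-(2,6,6-trimethylcyclohex-1-en-1-yl)non-6-en-4-yn-3-yl methyl carbonate F13. Palladium-catalysed hydrogenolysis with ammonium formate (Pd2(dba)3·CHCl3, n-Bu3P, THF, rt) delivers hydride to the alkyne carbon remote from the carbonate and should give 19.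

3. Step 3. Substitution at the neopentyl-like allylic bromide may be slow, 1,4-elimination by the strongly basic dianion may compete, and the crude bromide may decompose before it reacts. The fallback sets out from aldehyde 1 and returns at acetylide 6, and it avoids the bromide altogether. Aldol condensation of 1 with acetone (NaOH) should give β-ionone F14. Copper hydride conjugate reduction (cat. Stryker's reagent, PhSiH3) should give dihydro-β-ionone F15; both ketones are also commercial. Kinetic enolisation at the methyl group (LDA, −78 °C) and trapping with ClP(O)(OEt)2 should give diethyl 4-(2,6,6-trimethylcyclohex-1-en-1-yl)but-1-en-2-yl phosphate F16. Elimination with LDA (2.2 equiv) should give the terminal alkyne 4-(2,6,6-trimethylcyclohex-1-en-1-yl)but-1-yne F17. n-BuLi regenerates acetylide 6, which is acylated with ClCO2Me to 7 as in step 3.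

Further compounds
F1 | step 14 | (2E)-5-{2,5-bis[(tert-butyldimethylsilyl)oxy]phenyl}-3-methylpent-2-en-1-ol | OC/C=C(C)/CCc1cc(O[Si](C)(C)C(C)(C)C)ccc1O[Si](C)(C)C(C)(C)C
F2 | step 14 | (2E)-5-{2,5-bis[(tert-butyldimethylsilyl)oxy]phenyl}-3-methylpent-2-en-1-yl methyl carbonate | COC(=O)OC/C=C(C)/CCc1cc(O[Si](C)(C)C(C)(C)C)ccc1O[Si](C)(C)C(C)(C)C
F3 | step 14 | (2E)-5-(2,5-dihydroxyphenyl)-3-methylpent-2-en-1-yl methyl carbonate | COC(=O)OC/C=C(C)/CCc1cc(O)ccc1O
F4 | step 14 | (2R)-2-ethenyl-2-methyl-3,4-dihydro-2H-chromen-6-ol | C=C[C@@]1(C)CCc2cc(O)ccc2O1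
F5 | step 14 | (2R)-6-[(tert-butyldimethylsilyl)oxy]-2-ethenyl-2-methylchromane | C=C[C@@]1(C)CCc2cc(O[Si](C)(C)C(C)(C)C)ccc2O1
F6 | step 14 | (2R)-6-[(tert-butyldimethylsilyl)oxy]-2-methylchromane-2-carbaldehyde | O=C[C@@]1(C)CCc2cc(O[Si](C)(C)C(C)(C)C)ccc2O1
F7 | step 14 | (2Z)-1-bromo-3-methyl-5-(2,6,6-trimethylcyclohex-1-en-1-yl)pent-2-ene | BrC/C=C(C)\CCC1=C(C)CCCC1(C)C
F8 | step 14 | diethyl [(2Z)-3-methyl-5-(2,6,6-trimethylcyclohex-1-en-1-yl)pent-2-en-1-yl]phosphonate | CCOP(=O)(OCC)C/C=C(C)\CCC1=C(C)CCCC1(C)C
F9 | step 14 | (2R)-6-[(tert-butyldimethylsilyl)oxy]-2-methyl-2-[(1E,3Z)-4-methyl-6-(2,6,6-trimethylcyclohex-1-en-1-yl)hexa-1,3-dien-1-yl]chromane | CC1=C(CC/C(C)=C\C=C\[C@@]2(C)CCc3cc(O[Si](C)(C)C(C)(C)C)ccc3O2)C(C)(C)CCC1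
F10 | step 12 | (3Z)-1,1-dibromo-4-methyl-6-(2,6,6-trimethylcyclohex-1-en-1-yl)hexa-1,3-diene | BrC(Br)=C/C=C(C)\CCC1=C(C)CCCC1(C)C
F11 | step 12 | 2-methylchromane-2,6-diol | CC1(O)CCc2cc(O)ccc2O1
F12 | step 12 | 4-{2,5-bis[(tert-butyldimethylsilyl)oxy]phenyl}butan-2-one | CC(=O)CCc1cc(O[Si](C)(C)C(C)(C)C)ccc1O[Si](C)(C)C(C)(C)C
F13 | step 12 | rac-(6Z)-1-{2,5-bis[(tert-butyldimethylsilyl)oxy]phenyl}-3,7-dimethyl-9-(2,6,6-trimethylcyclohex-1-en-1-yl)non-6-en-4-yn-3-yl methyl carbonate | COC(=O)OC(C)(CCc1cc(O[Si](C)(C)C(C)(C)C)ccc1O[Si](C)(C)C(C)(C)C)C#C/C=C(C)\CCC1=C(C)CCCC1(C)C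
F14 | step 3 | β-ionone | CC(=O)/C=C/C1=C(C)CCCC1(C)C
F15 | step 3 | dihydro-β-ionone | CC(=O)CCC1=C(C)CCCC1(C)C
F16 | step 3 | diethyl 4-(2,6,6-trimethylcyclohex-1-en-1-yl)but-1-en-2-yl phosphate | C=C(CCC1=C(C)CCCC1(C)C)OP(=O)(OCC)OCC
F17 | step 3 | 4-(2,6,6-trimethylcyclohex-1-en-1-yl)but-1-yne | C#CCCC1=C(C)CCCC1(C)C
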